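**Retrosynthetic overview**
- The target comes from its hydroquinone dimethyl ether by thiolate demethylation. The only late adjustments before that are removal of a C1 ketone (Wolff–Kishner) and exchange of a C8 enol ether oxygen for methyl (enol triflate, Negishi).
- Ring A is taken whole from 2,5-dimethyl-1,4-benzoquinone. Its C3 methyl and C4 methylene are fixed on the ene-dione by organocerium addition, hydroxyl-directed hydrogenation and Peterson elimination.
- Key disconnection: ring B is closed onto the quinone by a catalytic enantioselective Diels–Alder reaction that breaks the quinone's symmetry and sets C9 and C10 (C5 by epimerization). The aryl–CH2 bond is never disconnected; the complete arylacetic acid arrives on the diene.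
- The diene comes from Heck coupling of an aryl iodide with penta-1,4-dien-3-ol and Z-selective silylation. The quinone comes from aerobic oxidation of 2,5-dimethylphenol. Ring order: A (as quinone), then B.

Locants and faces: the decalin is numbered as a drimane (C10 = methyl-bearing fusion carbon, C5 = the other fusion carbon, ring A = C1–C5/C10, ring B = C5–C10, C9 carries the arylmethyl group). β is the face of the C10 methyl. ArH = 4-(carboxymethyl)-2,5-dimethoxyphenyl; ArSi = its triisopropylsilyl ester.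

Assumption: the (S)-catalyst is written as the antipode that gives the 10β-methyl series drawn; if the first run shows the opposite facial sense, the (R)-catalyst is used and nothing else changes.

Step 1
Reactants: 1 2,5-dimethylphenol
Product: 2 2,5-dimethyl-1,4-benzoquinone
Conditions: O2 (1 atm), Co(salen) (C16H14CoN2O2, 5 mol%), DMF, rt
Reagents that add atoms: dioxygen (O=O)
Why: Co(salen)-catalysed aerobic phenol oxidation (salcomine oxidation) dearomatizes the xylenol at its free para position to the symmetric p-quinone that later becomes ring A with both methyl groups already in place.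

Step 2
Reactants: 3 (2,5-dimethoxyphenyl)acetic acid
Product: 4 (4-iodo-2,5-dimethoxyphenyl)acetic acid
Conditions: ICl, AcOH, rt
Reagents that add atoms: iodine monochloride (ClI)
Why: electrophilic aromatic iodination goes para to the CH2 group and ortho to a methoxy group, the most activated and least hindered position of the hydroquinone dimethyl ether.

Step 3
Reactants: 4 (4-iodo-2,5-dimethoxyphenyl)acetic acid; 5 penta-1,4-dien-3-ol
Product: 6 [2,5-dimethoxy-4-(3-oxopent-4-en-1-yl)phenyl]acetic acid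
Conditions: Pd(OAc)2 (5 mol%), NaHCO3, Bu4NCl, DMF, 45 °C (fourfold excess of 5); HCl work-up
Reagents that add atoms: none
Why: Heck reaction under Jeffery conditions, in which the aryl group adds to a terminal vinyl carbon and β-hydride elimination toward the carbinol gives the enol and hence the aryl-ethyl vinyl ketone, the excess dienol suppressing a second arylation.

Step 4
Reactants: 6 [2,5-dimethoxy-4-(3-oxopent-4-en-1-yl)phenyl]acetic acid
Product: 7 triisopropylsilyl {2,5-dimethoxy-4-[(2Z)-3-(triisopropylsilyloxy)penta-2,4-dien-1-yl]phenyl}acetate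
Conditions: TIPSOTf (2.3 equiv), Et3N, CH2Cl2, −78 → 0 °C
Reagents that add atoms: triisopropylsilyl triflate (CC(C)[Si](OS(=O)(=O)C(F)(F)F)(C(C)C)C(C)C)
Why: soft enolization and O-silylation on the only enolizable side of the vinyl ketone gives the 2-silyloxy diene as the preferred Z enol ether (arylmethyl group outside in the s-cis diene), and the acid is masked at the same time as its silyl ester.

Step 5
Reactants: 7 silyl dienol ether; 2 2,5-dimethyl-1,4-benzoquinone
Product: 9 trans-fused ene-dione 9α-(ArSi-CH2)-3,10β-dimethyl-8-(triisopropylsilyloxy)-5α-H-decalin-2,7-diene-1,4-dione, via cis-fused cycloadduct 8 (not isolated)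
Conditions: (S)-oxazaborolidine from α,α-diphenylprolinol and o-tolylboronic acid (C24H24BNO, 20 mol%), HNTf2 (20 mol%), CH2Cl2, −78 → −40 °C; then Et3N, DBU (0.5 equiv), rt
Reagents that add atoms: none
Why: Corey-type cationic oxazaborolidine-catalysed Diels–Alder reaction in which the catalyst binds a quinone C=O at the lone pair syn to the vinylic C–H, the siloxy-activated terminus C9 attacks the methyl-bearing β-carbon (the selection rules for 2,5-dimethylbenzoquinone and 2-silyloxydienes), endo addition of the Z-diene puts the arylmethyl group anti to the new angular methyl, one face of one of the two equivalent quinone double bonds is chosen by the catalyst, and DBU then equilibrates C5 to the trans fusion, which keeps the C9 substituent pseudoaxial and free of A(1,2) strain against the C8 silyloxy group.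

Step 6
Reactants: 9 trans-fused ene-dione
Product: 10 9α-(ArSi-CH2)-4β-hydroxy-3,10β-dimethyl-8-(triisopropylsilyloxy)-4α-(trimethylsilylmethyl)-5α-H-decalin-2,7-dien-1-one
Conditions: Me3SiCH2Li, CeCl3, THF, −78 °C; H2O
Reagents that add atoms: (trimethylsilyl)methyllithium ([Li]C[Si](C)(C)C)
Why: non-basic organocerium 1,2-addition (first half of a Peterson olefination) goes only to the C4 carbonyl because the C1 carbonyl is shielded by the quaternary C10 and the axial arylmethyl group, and it enters from the α face opposite the 1,3-diaxial C10 methyl so that the new hydroxyl is β.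

Step 7
Reactants: 10 tertiary allylic β-hydroxysilane
Product: 12 9α-(ArSi-CH2)-3α,10β-dimethyl-4-methylidene-8-(triisopropylsilyloxy)-5α-H-decal-7-en-1-one, via saturated β-hydroxysilane 11 (not isolated)
Conditions: H2 (1 atm), [Ir(cod)(PCy3)(py)]PF6 (5 mol%), CH2Cl2, 0 °C; then camphorsulfonic acid (10 mol%), 0 °C
Reagents that add atoms: none
Why: hydroxyl-directed hydrogenation (Crabtree–Stork) delivers H2 to C2=C3 from the β face of the C4 alcohol, which makes the C3 methyl α (axial) against the thermodynamic preference, and acid-induced Peterson elimination then gives only the exocyclic methylene so that C3 can no longer epimerize.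

Step 8
Reactants: 12 silyl enol ether ketone
Product: 13 9α-(ArH-CH2)-3α,10β-dimethyl-4-methylidene-1-oxo-5α-H-decal-7-en-8-yl trifluoromethanesulfonate
Conditions: CsF (4 equiv), PhNTf2 (2 equiv), DME, rt; 1 M HCl work-up
Reagents that add atoms: N-phenylbis(trifluoromethanesulfonimide) (O=S(=O)(N(c1ccccc1)S(=O)(=O)C(F)(F)F)C(F)(F)F)
Why: fluoride cleaves both silyl groups and the cesium enolate released regiospecifically at C7=C8–O is trapped as the enol triflate (enolate O-sulfonylation), the side chain being a carboxylate with no acidic C–H at this point, so the olefin position set by the cycloaddition is kept.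

Step 9
Reactants: 13 enol triflate
Product: 14 9α-(ArH-CH2)-3α,8,10β-trimethyl-4-methylidene-5α-H-decal-7-en-1-one
Conditions: MeZnCl (3 equiv), Pd(PPh3)4 (5 mol%), THF, 50 °C; 1 M HCl work-up
Reagents that add atoms: methylzinc chloride (C[Zn]Cl)
Why: Negishi cross-coupling replaces the triflate by methyl with retention of the C7=C8 position, the hindered C1 ketone and the zinc carboxylate being inert to the organozinc.

Step 10
Reactants: 14 keto acid
Product: 15 2-(4-{[(1R,4aS,6R,8aR)-2,6,8a-trimethyl-5-methylidene-1,4,4a,5,6,7,8,8a-octahydronaphthalen-1-yl]methyl}-2,5-dimethoxyphenyl)acetic acid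
Conditions: N2H4·H2O, KOH, diethylene glycol, 130 °C then 200 °C; HCl work-up
Reagents that add atoms: none
Why: Wolff–Kishner reduction (Huang-Minlon procedure) removes the C1 carbonyl, the only carbonyl left besides the carboxylate, while the isolated olefins and the aryl methyl ethers are stable to hot alkali.

Step 11
Reactants: 15 dimethyl ether acid
Product: 16 2-(4-{[(1R,4aS,6R,8aR)-2,6,8a-trimethyl-5-methylidene-1,4,4a,5,6,7,8,8a-octahydronaphthalen-1-yl]methyl}-2,5-dihydroxyphenyl)acetic acid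
Conditions: n-BuSLi (10 equiv), HMPA, 110 °C, argon; degassed 1 M HCl work-up
Reagents that add atoms: none
Why: SN2 demethylation of both aryl methyl ethers by thiolate frees the hydroquinone under basic, non-oxidizing conditions, so neither acid-induced chromane formation at C7=C8 nor oxidative decarboxylation of the arylacetic acid can occur.

**Compound list**
1 | 2,5-dimethylphenol | Cc1ccc(C)c(O)c1 | starting material
2 | 2,5-dimethyl-1,4-benzoquinone | CC1=CC(=O)C(C)=CC1=O | intermediate
3 | (2,5-dimethoxyphenyl)acetic acid | COc1ccc(OC)c(CC(=O)O)c1 | starting material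
4 | (4-iodo-2,5-dimethoxyphenyl)acetic acid | COc1cc(I)c(OC)cc1CC(=O)O | intermediate
5 | penta-1,4-dien-3-ol | C=CC(O)C=C | starting material
6 | [2,5-dimethoxy-4-(3-oxopent-4-en-1-yl)phenyl]acetic acid | C=CC(=O)CCc1cc(OC)c(CC(=O)O)cc1OC | intermediate
7 | triisopropylsilyl {2,5-dimethoxy-4-[(2Z)-3-(triisopropylsilyloxy)penta-2,4-dien-1-yl]phenyl}acetate | C=C/C(O[Si](C(C)C)(C(C)C)C(C)C)=C/Cc1cc(OC)c(CC(=O)O[Si](C(C)C)(C(C)C)C(C)C)cc1OC | intermediate
8 | cis-fused cycloadduct: 9α-(ArSi-CH2)-3,10β-dimethyl-8-(triisopropylsilyloxy)-5β-H-decalin-2,7-diene-1,4-dione | O=C1C(C)=CC(=O)[C@]2(C)[C@H](Cc3cc(OC)c(CC(=O)O[Si](C(C)C)(C(C)C)C(C)C)cc3OC)C(O[Si](C(C)C)(C(C)C)C(C)C)=CC[C@H]12 | intermediate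
9 | trans-fused ene-dione: 9α-(ArSi-CH2)-3,10β-dimethyl-8-(triisopropylsilyloxy)-5α-H-decalin-2,7-diene-1,4-dione | O=C1C(C)=CC(=O)[C@]2(C)[C@H](Cc3cc(OC)c(CC(=O)O[Si](C(C)C)(C(C)C)C(C)C)cc3OC)C(O[Si](C(C)C)(C(C)C)C(C)C)=CC[C@@H]12 | intermediate
10 | 9α-(ArSi-CH2)-4β-hydroxy-3,10β-dimethyl-8-(triisopropylsilyloxy)-4α-(trimethylsilylmethyl)-5α-H-decalin-2,7-dien-1-one | C[Si](C)(C)C[C@]1(O)C(C)=CC(=O)[C@]2(C)[C@H](Cc3cc(OC)c(CC(=O)O[Si](C(C)C)(C(C)C)C(C)C)cc3OC)C(O[Si](C(C)C)(C(C)C)C(C)C)=CC[C@@H]12 | intermediate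
11 | 9α-(ArSi-CH2)-4β-hydroxy-3α,10β-dimethyl-8-(triisopropylsilyloxy)-4α-(trimethylsilylmethyl)-5α-H-decal-7-en-1-one | C[Si](C)(C)C[C@]1(O)[C@H](C)CC(=O)[C@]2(C)[C@H](Cc3cc(OC)c(CC(=O)O[Si](C(C)C)(C(C)C)C(C)C)cc3OC)C(O[Si](C(C)C)(C(C)C)C(C)C)=CC[C@@H]12 | intermediate
12 | 9α-(ArSi-CH2)-3α,10β-dimethyl-4-methylidene-8-(triisopropylsilyloxy)-5α-H-decal-7-en-1-one | C=C1[C@H](C)CC(=O)[C@]2(C)[C@H](Cc3cc(OC)c(CC(=O)O[Si](C(C)C)(C(C)C)C(C)C)cc3OC)C(O[Si](C(C)C)(C(C)C)C(C)C)=CC[C@@H]12 | intermediate
13 | 9α-(ArH-CH2)-3α,10β-dimethyl-4-methylidene-1-oxo-5α-H-decal-7-en-8-yl trifluoromethanesulfonate | C=C1[C@H](C)CC(=O)[C@]2(C)[C@H](Cc3cc(OC)c(CC(=O)O)cc3OC)C(OS(=O)(=O)C(F)(F)F)=CC[C@@H]12 | intermediate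
14 | 9α-(ArH-CH2)-3α,8,10β-trimethyl-4-methylidene-5α-H-decal-7-en-1-one | C=C1[C@H](C)CC(=O)[C@]2(C)[C@H](Cc3cc(OC)c(CC(=O)O)cc3OC)C(C)=CC[C@@H]12 | intermediate
15 | 2-(4-{[(1R,4aS,6R,8aR)-2,6,8a-trimethyl-5-methylidene-1,4,4a,5,6,7,8,8a-octahydronaphthalen-1-yl]methyl}-2,5-dimethoxyphenyl)acetic acid | C=C1[C@H](C)CC[C@]2(C)[C@H](Cc3cc(OC)c(CC(=O)O)cc3OC)C(C)=CC[C@@H]12 | intermediate
16 | 2-(4-{[(1R,4aS,6R,8aR)-2,6,8a-trimethyl-5-methylidene-1,4,4a,5,6,7,8,8a-octahydronaphthalen-1-yl]methyl}-2,5-dihydroxyphenyl)acetic acid | C=C1[C@H](C)CC[C@]2(C)[C@H](Cc3cc(O)c(CC(=O)O)cc3O)C(C)=CC[C@@H]12 | target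

Total step count: 11. Longest linear sequence: 10 steps (3 → 16); step 1 is a one-step side branch.

**Steps most likely to fail**

Step 5. The diene terminus that must bond to the methyl-bearing quinone carbon is itself substituted, which goes beyond the published diene scope, so rate, orientation and ee may all suffer. The fallback sets out from 6 and comes back at 14. It replaces the C8 oxygen by a silylmethyl group, which polarizes the diene the same way and is itself the masked methyl. KHMDS (2.2 equiv) and PhNTf2 convert 6 into the (Z)-dienyl triflate acid F1. Pd-catalysed Kumada coupling with Me3SiCH2MgCl followed by TIPSOTf/Et3N gives the 2-(trimethylsilylmethyl)diene silyl ester F2. The same cycloaddition and epimerization with 2 give the trans-fused ene-dione F3. The chemistry of step 6 gives carbinol F4, and hydrogenation as in step 7 with KH for the Peterson elimination gives the methylene ketone acid F5. TBAF in wet DMSO at 80 °C (protodesilylation of the allylsilane at the CH2 terminus) gives 14, so steps 8 and 9 are not needed.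

Step 7. The tertiary allylic β-silyl carbinol may ionize on the acidic iridium catalyst before hydrogen is delivered, or the silyl enol ether may be reduced. The fallback sets out from 9 and comes back at 11. Luche reduction (NaBH4, CeCl3, MeOH, −78 °C) attacks C4 from the α face and gives the 4β-allylic alcohol F6. Directed hydrogenation of this robust secondary alcohol with [Rh(nbd)(dppb)]BF4 gives the 3α-methyl hydroxy ketone F7. Dess–Martin oxidation (NaHCO3 buffer) gives the 1,4-dione F8. The non-basic organocerium reagent of step 6 then adds to C4 of F8 without epimerizing C3 and gives 11, which is eliminated as in step 7.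

Step 8. Proton exchange between the cesium enolate and the C1 ketone would scramble the triflate position. The fallback sets out from 12 and comes back at 15. It removes the ketone first under mild conditions: TsNHNH2 (THF, 60 °C) gives the C1 tosylhydrazone F9. Catecholborane followed by NaOAc·3H2O (Kabalka reduction) gives the C1-deoxy silyl enol ether acid F10, the silyl ester being lost on work-up. CsF/PhNTf2 (with Cs2CO3) now gives the C1-deoxy enol triflate acid F11 with no competing ketone. Negishi methylation as in step 9 gives 15, so step 10 is not needed.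

**Further compounds**
F1 | step 5 | {4-[(2Z)-3-(trifluoromethanesulfonyloxy)penta-2,4-dien-1-yl]-2,5-dimethoxyphenyl}acetic acid | C=C/C(OS(=O)(=O)C(F)(F)F)=C/Cc1cc(OC)c(CC(=O)O)cc1OC
F2 | step 5 | triisopropylsilyl {2,5-dimethoxy-4-[(2Z)-3-(trimethylsilylmethyl)penta-2,4-dien-1-yl]phenyl}acetate | C=C/C(C[Si](C)(C)C)=C/Cc1cc(OC)c(CC(=O)O[Si](C(C)C)(C(C)C)C(C)C)cc1OC
F3 | step 5 | 9α-(ArSi-CH2)-3,10β-dimethyl-8-(trimethylsilylmethyl)-5α-H-decalin-2,7-diene-1,4-dione | O=C1C(C)=CC(=O)[C@]2(C)[C@H](Cc3cc(OC)c(CC(=O)O[Si](C(C)C)(C(C)C)C(C)C)cc3OC)C(C[Si](C)(C)C)=CC[C@@H]12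
F4 | step 5 | 9α-(ArSi-CH2)-4β-hydroxy-3,10β-dimethyl-4α,8-bis(trimethylsilylmethyl)-5α-H-decalin-2,7-dien-1-one | C[Si](C)(C)C[C@]1(O)C(C)=CC(=O)[C@]2(C)[C@H](Cc3cc(OC)c(CC(=O)O[Si](C(C)C)(C(C)C)C(C)C)cc3OC)C(C[Si](C)(C)C)=CC[C@@H]12
F5 | step 5 | 9α-(ArH-CH2)-3α,10β-dimethyl-4-methylidene-8-(trimethylsilylmethyl)-5α-H-decal-7-en-1-one | C=C1[C@H](C)CC(=O)[C@]2(C)[C@H](Cc3cc(OC)c(CC(=O)O)cc3OC)C(C[Si](C)(C)C)=CC[C@@H]12
F6 | step 7 | 9α-(ArSi-CH2)-4β-hydroxy-3,10β-dimethyl-8-(triisopropylsilyloxy)-5α-H-decalin-2,7-dien-1-one | O[C@H]1C(C)=CC(=O)[C@]2(C)[C@H](Cc3cc(OC)c(CC(=O)O[Si](C(C)C)(C(C)C)C(C)C)cc3OC)C(O[Si](C(C)C)(C(C)C)C(C)C)=CC[C@@H]12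
F7 | step 7 | 9α-(ArSi-CH2)-4β-hydroxy-3α,10β-dimethyl-8-(triisopropylsilyloxy)-5α-H-decal-7-en-1-one | O[C@H]1[C@H](C)CC(=O)[C@]2(C)[C@H](Cc3cc(OC)c(CC(=O)O[Si](C(C)C)(C(C)C)C(C)C)cc3OC)C(O[Si](C(C)C)(C(C)C)C(C)C)=CC[C@@H]12
F8 | step 7 | 9α-(ArSi-CH2)-3α,10β-dimethyl-8-(triisopropylsilyloxy)-5α-H-decal-7-ene-1,4-dione | O=C1[C@H](C)CC(=O)[C@]2(C)[C@H](Cc3cc(OC)c(CC(=O)O[Si](C(C)C)(C(C)C)C(C)C)cc3OC)C(O[Si](C(C)C)(C(C)C)C(C)C)=CC[C@@H]12
F9 | step 8 | C1 p-toluenesulfonylhydrazone of 12 | C=C1[C@H](C)CC(=NNS(=O)(=O)c4ccc(C)cc4)[C@]2(C)[C@H](Cc3cc(OC)c(CC(=O)O[Si](C(C)C)(C(C)C)C(C)C)cc3OC)C(O[Si](C(C)C)(C(C)C)C(C)C)=CC[C@@H]12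
F10 | step 8 | 9α-(ArH-CH2)-3α,10β-dimethyl-4-methylidene-8-(triisopropylsilyloxy)-5α-H-decal-7-ene | C=C1[C@H](C)CC[C@]2(C)[C@H](Cc3cc(OC)c(CC(=O)O)cc3OC)C(O[Si](C(C)C)(C(C)C)C(C)C)=CC[C@@H]12
F11 | step 8 | 9α-(ArH-CH2)-3α,10β-dimethyl-4-methylidene-5α-H-decal-7-en-8-yl trifluoromethanesulfonate | C=C1[C@H](C)CC[C@]2(C)[C@H](Cc3cc(OC)c(CC(=O)O)cc3OC)C(OS(=O)(=O)C(F)(F)F)=CC[C@@H]12
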